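Numbered as in its name (C1, C4 carbonyl; C2 OH; C3 hexadecyl; C5 OMe; C6 H), the quinone ring bears oxygen on C1, C2, C4 and C5, so it is the enol form of a cyclohexane-1,2,4,5-tetraone. That tetraone is the head-to-tail dimer of two 2-oxo acyl units: C3–C2–C1, with the hexadecyl chain on C3, and C6–C5–C4. The route rests on this disconnection. A crossed double Claisen condensation of ethyl 2-oxononadecanoate with ethyl pyruvate forms the C1–C6 and C3–C4 bonds in one operation and delivers the ring directly at the quinone oxidation level. The precursors are two open-chain 2-oxo esters. A final acid-catalysed etherification puts the methyl group on the unhindered C5 oxygen.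

Key step: step 2

Remark: 7 is drawn in the enol form that keeps the two former ester carbons as the carbonyls C1 and C4; its two enol forms are equivalent and interconvert fast, so they are one compound.

Step 1
Reactants: 1 1-bromoheptadecane; 2 diethyl oxalate
Product: 4 ethyl 2-oxononadecanoate, via heptadecylmagnesium bromide 3 (not isolated)
Conditions: Mg turnings, cat. I2, THF, reflux; then added to 2 (3 equiv), THF–Et2O, −78 °C; aq. HCl quench at −78 °C
Reagents that add atoms: magnesium, [Mg] (retained only in intermediate 3)
Why: Grignard formation followed by inverse addition to excess diethyl oxalate at −78 °C should stop at mono-acylation, because the tetrahedral magnesium alkoxide survives until the acidic quench (Grignard acylation of an oxalate diester); no stereocenter is formed.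

Step 2
Reactants: 4 ethyl 2-oxononadecanoate; 5 ethyl pyruvate
Product: 7 3-hexadecyl-2,5-dihydroxy-1,4-benzoquinone, via ethyl 2,4,5-trioxodocosanoate 6 (not isolated)
Conditions: NaOEt (5 equiv), Et2O–EtOH, 0 °C; 5 (3 equiv) added slowly over several hours; rt, 24 h; then aq. HCl
Reagents that add atoms: none
Why: NaOEt enolises both 2-oxo esters; the methyl-derived enolate of 5 acylates at the ester carbonyl of 4 (Claisen condensation, C1–C6 bond) to give the stabilised enolate of 6, and the methylene of 6 that bears the hexadecyl chain then attacks the remaining ester carbonyl (Dieckmann condensation, C3–C4 bond); loss of the second ethoxide gives the cyclohexane-1,2,4,5-tetraone, which enolises to 7 and rests as its disodium salt until the HCl quench. The closest known reaction type is the ethoxide-induced self-condensation of 2-oxo esters to 3,6-dialkyl-2,5-dihydroxy-1,4-benzoquinones, run here as its crossed version; the opposite order of the two acylations ends in the same ring. The six-membered ring closes by 6-exo-trig attack of the enolate carbon on the ester carbonyl. No stereocenter is formed. The step needs crossed over self-condensation and C-acylation over aldol addition to the ketone carbonyls: 5 is cheap, is used in excess and is added slowly, so that 4 meets mainly the pyruvate partner, and the self-condensation products of 5 have no lipophilic chain and stay in the aqueous phase. Aldol adducts can revert under ethoxide, whereas each acylation is pulled forward by deprotonation and the sequence ends in the doubly deprotonated quinone, the thermodynamic sink.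

Step 3
Reactants: 7 3-hexadecyl-2,5-dihydroxy-1,4-benzoquinone
Product: 8 3-hexadecyl-2-hydroxy-5-methoxy-1,4-benzoquinone
Conditions: MeOH–THF, cat. H2SO4, 50 °C, stopped when 7 is consumed
Reagents that add atoms: methanol, CO
Why: Acid-catalysed addition of MeOH to the protonated vinylogous acid followed by loss of water (vinylogous Fischer esterification) should etherify the C5 hydroxyl beside C6–H, since an ether at C2 would be forced out of conjugation by the hexadecyl chain on C3, so that rate and equilibrium both favour C5; no stereocenter is involved.

Compound list
1 | 1-bromoheptadecane | CCCCCCCCCCCCCCCCCBr | starting material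
2 | diethyl oxalate | CCOC(=O)C(=O)OCC | starting material
3 | heptadecylmagnesium bromide | CCCCCCCCCCCCCCCCC[Mg]Br | intermediate
4 | ethyl 2-oxononadecanoate | CCCCCCCCCCCCCCCCCC(=O)C(=O)OCC | intermediate
5 | ethyl pyruvate (ethyl 2-oxopropanoate) | CC(=O)C(=O)OCC | starting material
6 | ethyl 2,4,5-trioxodocosanoate | CCCCCCCCCCCCCCCCCC(=O)C(=O)CC(=O)C(=O)OCC | intermediate
7 | 3-hexadecyl-2,5-dihydroxy-1,4-benzoquinone (3-hexadecyl-2,5-dihydroxycyclohexa-2,5-diene-1,4-dione) | CCCCCCCCCCCCCCCCC1=C(O)C(=O)C=C(O)C1=O | intermediate
8 | 3-hexadecyl-2-hydroxy-5-methoxy-1,4-benzoquinone (3-hexadecyl-2-hydroxy-5-methoxycyclohexa-2,5-diene-1,4-dione) | CCCCCCCCCCCCCCCCC1=C(O)C(=O)C=C(OC)C1=O | target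

Total step count: 3
Longest linear sequence: 3 steps (1 → 4 → 7 → 8)

Steps most likely to fail

Step 2. Aldol addition of either enolate to a ketone carbonyl followed by lactonisation, and self-condensation of each 2-oxo ester, may consume the partners faster than the crossed acylation. The fallback sets out from Grignard reagent 3 (made from 1 as in step 1) and comes back to the route at 7, passing through 6. Reagent 3 is added to N,N'-dimethoxy-N,N'-dimethyloxamide in THF at −78 °C, where the first addition should stop at the chelated magnesium hemiaminal. MeMgBr is then added to the same flask (−78 °C to 0 °C), and aqueous NH4Cl work-up should release both carbonyls to give icosane-2,3-dione F1. F1 is then condensed with diethyl oxalate 2 (excess) and NaOEt in EtOH–Et2O. Claisen acylation of the methyl group should give 6, which closes to 7 by the same Dieckmann step as in the route. Diethyl oxalate has neither an enolisable position nor a ketone carbonyl, so it can act only as the acyl donor, and either order of the two acylations leads to the same ring.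

Step 3. Etherification may run on to the second hydroxyl, or lose its site preference, before the starting quinone is consumed. The fallback sets out from 7 and comes back at 8. Exhaustive methylation (Me2SO4, K2CO3, acetone, reflux) should give 3-hexadecyl-2,5-dimethoxy-1,4-benzoquinone F2. Aqueous HClO4 in 1,4-dioxane at rt should then hydrolyse only the C2 methoxy group, which the C3 chain twists out of conjugation, leaving the C5 ether to give 8.

Step 1. A second addition of the Grignard reagent to the keto group once the tetrahedral intermediate collapses, and Wurtz-type coupling during the magnesium insertion, may erode the mono-acylation. The fallback sets out from 1 and comes back at 4. Ethyl 1,3-dithiane-2-carboxylate is deprotonated with NaH (DMF–toluene, 0 °C to rt) and alkylated with 1 to give ethyl 2-heptadecyl-1,3-dithiane-2-carboxylate F3; a stabilised carbanion cannot over-add. MeI and CaCO3 in aqueous MeCN at 50 °C should then unmask the ketone and give 4.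

Further compounds
F1 | step 2 | icosane-2,3-dione | CCCCCCCCCCCCCCCCCC(=O)C(=O)C
F2 | step 3 | 3-hexadecyl-2,5-dimethoxy-1,4-benzoquinone | CCCCCCCCCCCCCCCCC1=C(OC)C(=O)C=C(OC)C1=O
F3 | step 1 | ethyl 2-heptadecyl-1,3-dithiane-2-carboxylate | CCCCCCCCCCCCCCCCCC1(SCCCS1)C(=O)OCC
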